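**Retrosynthetic overview**

1. Target ⇒ labda-13(16),14-diene-7α,8α,19-triol: the (Z)-p-coumarate comes from a C19 phosphonoacetate by Still–Gennari olefination; the 7α,8α-diol from a C7 ketone (Δ7 silyl enol ether, Rubottom oxidation, axial-selective hydride reduction); the C12–C16 diene from the C11 aldehyde by Wittig methylenation and B-alkyl Suzuki–Miyaura coupling with chloroprene.
2. Bicyclic C11 aldehyde ⇒ acyclic (S)-trienal by a catalytic enantioselective intramolecular Diels–Alder reaction that forms C5–C10 and C8–C9; rings A and B are formed together in this one step, and no ring exists before it.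
3. Enabling feature: in ring B (C5–C6–C7–C8–C9–C10) the oxygen on C7 marks a C5=C6–C7(OSi)=C8 silyloxydiene, the cis pair C9–C11/C10–C20 marks an (E)-C9=C10 enal (C11 = CHO), and C1–C2–C3–C4 of ring A is the four-atom tether from C10 to C5.
4. Trienal ⇒ ethyl enone (enol silylation; ester → enal) ⇒ vinyl-bearing quaternary (S)-C4 ester (cross-metathesis with pent-1-en-3-one) ⇒ copper-catalysed enantioselective SN2′ allyl–alkyl coupling of an alkyl-9-BBN (from a Negishi carboalumination product) with a γ,γ-disubstituted allyl chloride.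

Key step: step 10

Remark on numbering: bicyclic compounds are named with labdane numbering. The decalin is C1–C10 with ring fusion C5/C10 (ring A = C1–C5, C10; ring B = C5–C10). C11–C16 is the side chain on C9, C17 the methyl on C8, C18 (α) and C19 (β) the substituents on C4, and C20 the methyl on C10. All bicyclic compounds have 5α-H, 9α-H, 10β-CH3, 4α-CH3 and a 4β-CH2O group.

Assumption: the TBS ether of hydroxyacetone, bis(2,2,2-trifluoroethyl)phosphonoacetic acid and chloroprene (stabilised solution) are taken as purchasable.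

**Route**

Step 1
Reactants: 1 pent-1-en-4-yne
Product: 3 methyl (2E)-3-methylhexa-2,5-dienoate, via alkenyl(dimethyl)alane 2 (not isolated)
Conditions: AlMe3 (2 equiv), Cp2ZrCl2 (0.2 equiv), ClCH2CH2Cl, 0 °C → rt; then n-BuLi, THF, −78 °C; ClCO2Me, −78 °C → rt
Reagents that add atoms: trimethylaluminium, C[Al](C)C; methyl chloroformate, COC(=O)Cl
Why: Negishi carboalumination adds CH3 and Al syn across the terminal alkyne with CH3 at the internal carbon, and the derived alanate is acylated with retention, so the (E)-β-methyl enoate should form stereospecifically while the isolated alkene is untouched.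

Step 2
Reactants: 4 1-[(tert-butyldimethylsilyl)oxy]propan-2-one; 5 triethyl phosphonoacetate
Product: 6 ethyl (2E)-4-[(tert-butyldimethylsilyl)oxy]-3-methylbut-2-enoate
Conditions: NaH, THF, 0 °C → rt; the minor (Z)-isomer is removed by chromatography
Reagents that add atoms: none
Why: Horner–Wadsworth–Emmons olefination of the methyl ketone with a stabilised phosphonate should favour the (E)-trisubstituted enoate under thermodynamic control of the oxaphosphetane.

Step 3
Reactants: 6 ethyl (2E)-4-[(tert-butyldimethylsilyl)oxy]-3-methylbut-2-enoate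
Product: 7 (2E)-4-[(tert-butyldimethylsilyl)oxy]-3-methylbut-2-en-1-ol
Conditions: i-Bu2AlH (2.2 equiv), CH2Cl2, −78 °C; aqueous potassium sodium tartrate
Reagents that add atoms: none
Why: 1,2-Reduction of the enoate by the aluminium hydride should give the allylic alcohol with the alkene geometry and the silyl ether unchanged.

Step 4
Reactants: 7 (2E)-4-[(tert-butyldimethylsilyl)oxy]-3-methylbut-2-en-1-ol
Product: 8 tert-butyl{[(2E)-4-chloro-2-methylbut-2-en-1-yl]oxy}dimethylsilane
Conditions: PPh3, N-chlorosuccinimide, CH2Cl2, −20 → 0 °C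
Reagents that add atoms: N-chlorosuccinimide, O=C1CCC(=O)N1Cl
Why: Appel-type chlorination displaces the alkoxyphosphonium of the primary allylic alcohol by chloride in an SN2 sense, without allylic transposition or loss of geometry.

Step 5
Reactants: 3 methyl (2E)-3-methylhexa-2,5-dienoate; 8 tert-butyl{[(2E)-4-chloro-2-methylbut-2-en-1-yl]oxy}dimethylsilane
Product: 10 methyl (2E,7S)-7-{[(tert-butyldimethylsilyl)oxy]methyl}-3,7-dimethylnona-2,8-dienoate, via B-alkyl-9-borabicyclononane 9 (not isolated)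
Conditions: 9-BBN-H dimer, THF, 0 °C → rt; then 8, CuCl (10 mol %), chiral hydroxyaryl-substituted imidazolinium chloride (N-heterocyclic carbene precursor, 11 mol %), KOMe (1.2 equiv), THF/1,4-dioxane, 25 °C
Reagents that add atoms: 9-borabicyclo[3.3.1]nonane, B1C2CCCC1CCC2 (boron residue in 9 only)
Why: Anti-Markovnikov hydroboration takes only the terminal alkene of 3, and the copper-catalysed γ-selective (SN2′) allyl–alkyl coupling of the alkylborane with the (E)-γ,γ-disubstituted allyl chloride creates the quaternary C4 centre, the ligand antipode being chosen so that the alkyl group is delivered to the enantioface giving (S).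

Step 6
Reactants: 10 methyl (2E,7S)-7-{[(tert-butyldimethylsilyl)oxy]methyl}-3,7-dimethylnona-2,8-dienoate; 11 pent-1-en-3-one
Product: 12 methyl (2E,7S,8E)-7-{[(tert-butyldimethylsilyl)oxy]methyl}-3,7-dimethyl-10-oxododeca-2,8-dienoate
Conditions: second-generation Hoveyda–Grubbs catalyst (5 mol %), 11 (5 equiv), CH2Cl2, 40 °C
Reagents that add atoms: none
Why: Olefin cross-metathesis of the vinyl group, which cannot homodimerise next to the quaternary carbon, with an excess of the enone should give the (E)-enone, the trisubstituted enoate alkene being inert.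

Step 7
Reactants: 12 methyl (2E,7S,8E)-7-{[(tert-butyldimethylsilyl)oxy]methyl}-3,7-dimethyl-10-oxododeca-2,8-dienoate
Product: 13 methyl (2E,7S,8E,10Z)-7-{[(tert-butyldimethylsilyl)oxy]methyl}-3,7-dimethyl-10-[(triisopropylsilyl)oxy]dodeca-2,8,10-trienoate
Conditions: i-Pr3SiOTf (1.2 equiv), Et3N (2 equiv), CH2Cl2, −78 → 0 °C
Reagents that add atoms: triisopropylsilyl trifluoromethanesulfonate, CC(C)[Si](OS(=O)(=O)C(F)(F)F)(C(C)C)C(C)C
Why: Soft enolisation (silyl triflate/amine) can only remove an α′-hydrogen of the ethyl ketone, because the γ-position C4 is quaternary and the ester is not enolised, and it should give mainly the (Z)-silyl enol ether of the cross-conjugated diene.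

Step 8
Reactants: 13 methyl (2E,7S,8E,10Z)-7-{[(tert-butyldimethylsilyl)oxy]methyl}-3,7-dimethyl-10-[(triisopropylsilyl)oxy]dodeca-2,8,10-trienoate
Product: 14 (2E,7S,8E,10Z)-7-{[(tert-butyldimethylsilyl)oxy]methyl}-3,7-dimethyl-10-[(triisopropylsilyl)oxy]dodeca-2,8,10-trien-1-ol
Conditions: i-Bu2AlH (2.5 equiv), CH2Cl2, −78 °C; aqueous potassium sodium tartrate
Reagents that add atoms: none
Why: Hydride reduction of the enoate to the allylic alcohol under neutral, fluoride-free conditions leaves the silyl dienol ether and the silyl ether intact.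

Step 9
Reactants: 14 (2E,7S,8E,10Z)-7-{[(tert-butyldimethylsilyl)oxy]methyl}-3,7-dimethyl-10-[(triisopropylsilyl)oxy]dodeca-2,8,10-trien-1-ol
Product: 15 (2E,7S,8E,10Z)-7-{[(tert-butyldimethylsilyl)oxy]methyl}-3,7-dimethyl-10-[(triisopropylsilyl)oxy]dodeca-2,8,10-trienal
Conditions: MnO2 (activated, 15 equiv), CH2Cl2, rt
Reagents that add atoms: none
Why: Allylic oxidation with MnO2 is specific for the allylic alcohol and should deliver the (E)-enal without touching the silyloxydiene.

Step 10
Reactants: 15 (2E,7S,8E,10Z)-7-{[(tert-butyldimethylsilyl)oxy]methyl}-3,7-dimethyl-10-[(triisopropylsilyl)oxy]dodeca-2,8,10-trienal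
Product: 16 19-[(tert-butyldimethylsilyl)oxy]-7-[(triisopropylsilyl)oxy]-12,13,14,15,16-pentanorlabd-6-en-11-al (8β-CH3, 9β-CHO)
Conditions: oxazaborolidinium triflimide from (R)-α,α-diphenylprolinol, o-tolylboroxine and Tf2NH (20 mol %, slight excess of oxazaborolidine over acid), CH2Cl2 (0.01 M), −78 → −20 °C; Et3N quench
Reagents that add atoms: none
Why: The protonated oxazaborolidine binds the formyl oxygen of the s-trans (E)-enal and lowers its LUMO, and the tethered silyloxydiene adds in a concerted, asynchronous [4+2] cycloaddition in which the C5–C10 bond (to the β-carbon of the enal) runs ahead of the C8–C9 bond, both suprafacially. The closest known reaction type is the oxazaborolidinium-catalysed enantioselective intramolecular Diels–Alder reaction of 2,8,10-trienals to trans-fused octalins, together with the Lewis acid-promoted cyclisation of such trienals. Ring A is closed as a six-membered ring by the C5–C10 bond across the four-atom tether C1–C4, which lies exo in a chair-like arrangement, and ring B is closed as the new cyclohexene (C5=C6–C7=C8 diene plus C9=C10 dienophile). C9 and C10 are fixed relative to each other by the (E)-geometry of the enal (CHO and C20 methyl cis), the trans ring fusion (5α-H, 10β-CH3) follows from the endo-formyl transition state, C8 follows from the (Z)-enol ether but is erased in step 14, and the absolute sense (diene onto the Si face of C9) is set by the catalyst, whose antipode is chosen by the formyl C–H···O binding model so that its aryl group covers the Re face. The step needs endo over exo and one π-face: the (E,E)-geometry and tether length allow only this regiochemistry, the quaternary C4 (no allylic hydrogen, Thorpe–Ingold compression) keeps the diene intact and reactive, and because CH3 and CH2OTBS on C4 are of similar size the substrate has little facial bias of its own, so the catalyst decides which C4/C5 diastereomer is formed.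

Step 11
Reactants: 16 19-[(tert-butyldimethylsilyl)oxy]-7-[(triisopropylsilyl)oxy]-12,13,14,15,16-pentanorlabd-6-en-11-al
Product: 17 19-[(tert-butyldimethylsilyl)oxy]-7-[(triisopropylsilyl)oxy]-13,14,15,16-tetranorlabda-6,11-diene
Conditions: Ph3PCH3Br, KN(SiMe3)2, THF, 0 °C → rt
Reagents that add atoms: methyltriphenylphosphonium bromide, C[P+](c1ccccc1)(c1ccccc1)c1ccccc1.[Br-]
Why: Wittig methylenation converts the hindered aldehyde into the C11=C12 vinyl group, and since the C9 substituent is already equatorial the basic ylide cannot erode C9.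

Step 12
Reactants: 17 19-[(tert-butyldimethylsilyl)oxy]-7-[(triisopropylsilyl)oxy]-13,14,15,16-tetranorlabda-6,11-diene; 18 2-chlorobuta-1,3-diene (chloroprene)
Product: 20 19-[(tert-butyldimethylsilyl)oxy]-7-[(triisopropylsilyl)oxy]labda-6,13(16),14-triene, via B-alkyl-9-borabicyclononane 19 (not isolated)
Conditions: 9-BBN-H dimer, THF, 0 → 40 °C; then 18, Pd(OAc)2 (5 mol %), SPhos (10 mol %), K3PO4 (3 M aq.), THF, 40 °C
Reagents that add atoms: 9-borabicyclo[3.3.1]nonane, B1C2CCCC1CCC2 (boron residue in 19 only)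
Why: 9-BBN hydroborates only the unhindered terminal vinyl group (boron on C12), and B-alkyl Suzuki–Miyaura coupling with the alkenyl chloride joins C12 to C13 and installs the 2-substituted buta-1,3-diene directly.

Step 13
Reactants: 20 19-[(tert-butyldimethylsilyl)oxy]-7-[(triisopropylsilyl)oxy]labda-6,13(16),14-triene
Product: 21 19-hydroxylabda-13(16),14-dien-7-one (8β-CH3 as formed; either C8 epimer converges in step 14)
Conditions: Bu4NF (3 equiv), THF, 0 °C → rt; H2O
Reagents that add atoms: none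
Why: Fluoride cleaves both Si–O bonds, the liberated enolate is protonated at C6 to give the C7 ketone, and the neopentyl silyl ether is removed in the same operation.

Step 14
Reactants: 21 19-hydroxylabda-13(16),14-dien-7-one
Product: 22 7,19-bis[(trimethylsilyl)oxy]labda-7,13(16),14-triene
Conditions: BrMgN(i-Pr)2 (from EtMgBr and i-Pr2NH, 3 equiv), Et2O, rt, 12 h; then Me3SiCl, Et3N, HMPA, rt; used crude
Reagents that add atoms: chlorotrimethylsilane, C[Si](C)(C)Cl
Why: Enolisation with the magnesium amide under equilibrating conditions should give the more substituted (C7=C8) enolate, which is trapped on oxygen together with the C19 alkoxide, so that the oxygen to come is directed to C8 and not to C6.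

Step 15
Reactants: 22 7,19-bis[(trimethylsilyl)oxy]labda-7,13(16),14-triene
Product: 24 8α,19-dihydroxylabda-13(16),14-dien-7-one, via 8α-silyloxy ketone 23 (not isolated)
Conditions: mCPBA (1.05 equiv), NaHCO3, CH2Cl2, −40 → 0 °C; then citric acid, MeOH, rt
Reagents that add atoms: 3-chloroperoxybenzoic acid, O=C(OO)c1cccc(Cl)c1
Why: Rubottom oxidation: the peracid epoxidises the electron-rich tetrasubstituted enol ether far faster than the 1,3-diene and from the α-face, because the β-face is blocked by the axial C20 methyl and the C9 side chain, and silyl migration then gives the 8α-oxygenated ketone (C8 set: 8α-OH, 8β-CH3).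

Step 16
Reactants: 24 8α,19-dihydroxylabda-13(16),14-dien-7-one
Product: 25 labda-13(16),14-diene-7α,8α,19-triol
Conditions: LiBH(s-Bu)3 (4 equiv), THF, −78 °C; aq. NH4Cl
Reagents that add atoms: none
Why: The bulky trialkylborohydride should attack the C7 carbonyl along the equatorial (β-face) trajectory, as it does in 4,4-disubstituted 3-oxo terpenoids, to give the axial 7α-alcohol cis to the 8α-hydroxyl.

Step 17
Reactants: 25 labda-13(16),14-diene-7α,8α,19-triol; 26 2-[bis(2,2,2-trifluoroethoxy)phosphoryl]acetic acid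
Product: 27 7α,8α-dihydroxylabda-13(16),14-dien-19-yl 2-[bis(2,2,2-trifluoroethoxy)phosphoryl]acetate
Conditions: DCC (1.1 equiv), DMAP (0.1 equiv), 26 (1.05 equiv), CH2Cl2, 0 °C
Reagents that add atoms: none
Why: Steglich esterification should acylate the primary C19 hydroxyl in preference to the axial secondary C7 hydroxyl flanked by a tertiary carbinol and to the tertiary C8 hydroxyl.

Step 18
Reactants: 27 7α,8α-dihydroxylabda-13(16),14-dien-19-yl 2-[bis(2,2,2-trifluoroethoxy)phosphoryl]acetate; 28 4-[(tert-butyldimethylsilyl)oxy]benzaldehyde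
Product: 29 7α,8α-dihydroxylabda-13(16),14-dien-19-yl (2Z)-3-{4-[(tert-butyldimethylsilyl)oxy]phenyl}prop-2-enoate
Conditions: KN(SiMe3)2 (1.05 equiv), 18-crown-6 (3 equiv), THF, −78 °C; then 28; light excluded
Reagents that add atoms: none
Why: Still–Gennari olefination: the electron-poor bis(trifluoroethyl)phosphonate anion, far more acidic than the free hydroxyls, adds to the aryl aldehyde and collapses kinetically to the (Z)-enoate.

Step 19
Reactants: 29 7α,8α-dihydroxylabda-13(16),14-dien-19-yl (2Z)-3-{4-[(tert-butyldimethylsilyl)oxy]phenyl}prop-2-enoate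
Product: 30 7α,8α-dihydroxylabda-13(16),14-dien-19-yl (2Z)-3-(4-hydroxyphenyl)prop-2-enoate (target)
Conditions: Bu4NF/AcOH (1:1, 1.5 equiv), THF, 0 °C, light excluded
Reagents that add atoms: none
Why: Buffered fluoride removes the aryl silyl ether under conditions that should neither isomerise the (Z)-enoate nor affect the diene or the diol.

**Compound list**

1 | pent-1-en-4-yne | C=CCC#C | starting material
2 | dimethyl[(1E)-2-methylpenta-1,4-dien-1-yl]alane | C=CC/C(C)=C/[Al](C)C | intermediate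
3 | methyl (2E)-3-methylhexa-2,5-dienoate | C=CC/C(C)=C/C(=O)OC | intermediate
4 | 1-[(tert-butyldimethylsilyl)oxy]propan-2-one | CC(=O)CO[Si](C)(C)C(C)(C)C | starting material
5 | triethyl phosphonoacetate | CCOC(=O)CP(=O)(OCC)OCC | starting material
6 | ethyl (2E)-4-[(tert-butyldimethylsilyl)oxy]-3-methylbut-2-enoate | CCOC(=O)/C=C(\C)CO[Si](C)(C)C(C)(C)C | intermediate
7 | (2E)-4-[(tert-butyldimethylsilyl)oxy]-3-methylbut-2-en-1-ol | OC/C=C(\C)CO[Si](C)(C)C(C)(C)C | intermediate
8 | tert-butyl{[(2E)-4-chloro-2-methylbut-2-en-1-yl]oxy}dimethylsilane | ClC/C=C(\C)CO[Si](C)(C)C(C)(C)C | intermediate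
9 | methyl (2E)-6-(9-borabicyclo[3.3.1]nonan-9-yl)-3-methylhex-2-enoate | COC(=O)/C=C(\C)CCCB1C2CCCC1CCC2 | intermediate
10 | methyl (2E,7S)-7-{[(tert-butyldimethylsilyl)oxy]methyl}-3,7-dimethylnona-2,8-dienoate | COC(=O)/C=C(\C)CCC[C@](C)(CO[Si](C)(C)C(C)(C)C)C=C | intermediate
11 | pent-1-en-3-one | CCC(=O)C=C | starting material
12 | methyl (2E,7S,8E)-7-{[(tert-butyldimethylsilyl)oxy]methyl}-3,7-dimethyl-10-oxododeca-2,8-dienoate | COC(=O)/C=C(\C)CCC[C@](C)(CO[Si](C)(C)C(C)(C)C)/C=C/C(=O)CC | intermediate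
13 | methyl (2E,7S,8E,10Z)-7-{[(tert-butyldimethylsilyl)oxy]methyl}-3,7-dimethyl-10-[(triisopropylsilyl)oxy]dodeca-2,8,10-trienoate | COC(=O)/C=C(\C)CCC[C@](C)(CO[Si](C)(C)C(C)(C)C)/C=C/C(O[Si](C(C)C)(C(C)C)C(C)C)=C/C | intermediate
14 | (2E,7S,8E,10Z)-7-{[(tert-butyldimethylsilyl)oxy]methyl}-3,7-dimethyl-10-[(triisopropylsilyl)oxy]dodeca-2,8,10-trien-1-ol | OC/C=C(\C)CCC[C@](C)(CO[Si](C)(C)C(C)(C)C)/C=C/C(O[Si](C(C)C)(C(C)C)C(C)C)=C/C | intermediate
15 | (2E,7S,8E,10Z)-7-{[(tert-butyldimethylsilyl)oxy]methyl}-3,7-dimethyl-10-[(triisopropylsilyl)oxy]dodeca-2,8,10-trienal | O=C/C=C(\C)CCC[C@](C)(CO[Si](C)(C)C(C)(C)C)/C=C/C(O[Si](C(C)C)(C(C)C)C(C)C)=C/C | intermediate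
16 | 19-[(tert-butyldimethylsilyl)oxy]-7-[(triisopropylsilyl)oxy]-12,13,14,15,16-pentanorlabd-6-en-11-al (5α-H, 8β-CH3, 9β-CHO, 10β-CH3) | O=C[C@H]1[C@@H](C)C(O[Si](C(C)C)(C(C)C)C(C)C)=C[C@H]2[C@@](C)(CO[Si](C)(C)C(C)(C)C)CCC[C@@]21C | intermediate
17 | 19-[(tert-butyldimethylsilyl)oxy]-7-[(triisopropylsilyl)oxy]-13,14,15,16-tetranorlabda-6,11-diene | C=C[C@H]1[C@@H](C)C(O[Si](C(C)C)(C(C)C)C(C)C)=C[C@H]2[C@@](C)(CO[Si](C)(C)C(C)(C)C)CCC[C@@]21C | intermediate
18 | 2-chlorobuta-1,3-diene (chloroprene) | C=CC(Cl)=C | starting material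
19 | 12-(9-borabicyclo[3.3.1]nonan-9-yl)-19-[(tert-butyldimethylsilyl)oxy]-7-[(triisopropylsilyl)oxy]-13,14,15,16-tetranorlabd-6-ene | C1CCC2CCCC1B2CC[C@H]1[C@@H](C)C(O[Si](C(C)C)(C(C)C)C(C)C)=C[C@H]2[C@@](C)(CO[Si](C)(C)C(C)(C)C)CCC[C@@]21C | intermediate
20 | 19-[(tert-butyldimethylsilyl)oxy]-7-[(triisopropylsilyl)oxy]labda-6,13(16),14-triene | C=CC(=C)CC[C@H]1[C@@H](C)C(O[Si](C(C)C)(C(C)C)C(C)C)=C[C@H]2[C@@](C)(CO[Si](C)(C)C(C)(C)C)CCC[C@@]21C | intermediate
21 | 19-hydroxylabda-13(16),14-dien-7-one (8β-CH3) | C=CC(=C)CC[C@H]1[C@@H](C)C(=O)C[C@H]2[C@@](C)(CO)CCC[C@@]21C | intermediate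
22 | 7,19-bis[(trimethylsilyl)oxy]labda-7,13(16),14-triene | C=CC(=C)CC[C@H]1C(C)=C(O[Si](C)(C)C)C[C@H]2[C@@](C)(CO[Si](C)(C)C)CCC[C@@]21C | intermediate
23 | 8α,19-bis[(trimethylsilyl)oxy]labda-13(16),14-dien-7-one | C=CC(=C)CC[C@H]1[C@](C)(O[Si](C)(C)C)C(=O)C[C@H]2[C@@](C)(CO[Si](C)(C)C)CCC[C@@]21C | intermediate
24 | 8α,19-dihydroxylabda-13(16),14-dien-7-one | C=CC(=C)CC[C@H]1[C@](C)(O)C(=O)C[C@H]2[C@@](C)(CO)CCC[C@@]21C | intermediate
25 | labda-13(16),14-diene-7α,8α,19-triol | C=CC(=C)CC[C@H]1[C@](C)(O)[C@H](O)C[C@H]2[C@@](C)(CO)CCC[C@@]21C | intermediate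
26 | 2-[bis(2,2,2-trifluoroethoxy)phosphoryl]acetic acid | OC(=O)CP(=O)(OCC(F)(F)F)OCC(F)(F)F | starting material
27 | 7α,8α-dihydroxylabda-13(16),14-dien-19-yl 2-[bis(2,2,2-trifluoroethoxy)phosphoryl]acetate | C=CC(=C)CC[C@H]1[C@](C)(O)[C@H](O)C[C@H]2[C@@](C)(COC(=O)CP(=O)(OCC(F)(F)F)OCC(F)(F)F)CCC[C@@]21C | intermediate
28 | 4-[(tert-butyldimethylsilyl)oxy]benzaldehyde | O=Cc1ccc(O[Si](C)(C)C(C)(C)C)cc1 | starting material
29 | 7α,8α-dihydroxylabda-13(16),14-dien-19-yl (2Z)-3-{4-[(tert-butyldimethylsilyl)oxy]phenyl}prop-2-enoate | C=CC(=C)CC[C@H]1[C@](C)(O)[C@H](O)C[C@H]2[C@@](C)(COC(=O)/C=C\c3ccc(O[Si](C)(C)C(C)(C)C)cc3)CCC[C@@]21C | intermediate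
30 | 7α,8α-dihydroxylabda-13(16),14-dien-19-yl (2Z)-3-(4-hydroxyphenyl)prop-2-enoate, (4S,5R,7R,8S,9R,10S) | C=CC(=C)CC[C@H]1[C@](C)(O)[C@H](O)C[C@H]2[C@@](C)(COC(=O)/C=C\c3ccc(O)cc3)CCC[C@@]21C | target

**Step count and risks**

Total step count: 19. Longest linear sequence: 18 steps (4 → 30 through steps 2–19); the branch from 1 joins at step 5.

Steps most likely to fail:

Step 10. The β,β-disubstituted enal may react sluggishly with the C5 terminus, which the C7 silyloxy group does not activate. The acid catalyst may isomerise the (E)-enal or protodesilylate the diene, and facial control may be incomplete. Fallback (auxiliary control in place of catalyst control), setting out from 12 and returning at 16: saponification of 12 (LiOH, THF/H2O) should give (2E,7S,8E)-7-{[(tert-butyldimethylsilyl)oxy]methyl}-3,7-dimethyl-10-oxododeca-2,8-dienoic acid F1. Its mixed pivalic anhydride (t-BuCOCl, Et3N) is coupled with lithiated (S)-4-benzyloxazolidin-2-one to the N-enoyl imide F2. i-Pr3SiOTf/Et3N gives the silyloxydiene imide F3. Me2AlCl (1.5 equiv, CH2Cl2, −30 °C) promotes the auxiliary-controlled intramolecular Diels–Alder reaction through the chelated s-cis imide, whose benzyl group covers the Re face of C9, giving the bicyclic imide F4. LiBH4 (THF/MeOH, 0 °C) cleaves the auxiliary to the primary C11 alcohol F5, and Dess–Martin periodinane oxidises F5 to 16.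

Step 5. The catalyst may discriminate poorly between CH3 and CH2OTBS on the γ-carbon, and some SN2 coupling may compete, so that C4 is formed with low enantiomeric purity. Fallback (no enantioselective step at C4; the cycloaddition does the sorting), setting out from 3 and 8 and returning at 16: the same hydroboration and coupling with an achiral copper catalyst (CuCl, 1,3-dimesitylimidazolium chloride, KOMe) gives racemic methyl (2E)-7-{[(tert-butyldimethylsilyl)oxy]methyl}-3,7-dimethylnona-2,8-dienoate F6. Steps 6–9 are run unchanged on the racemate to give the racemic enone F7, the racemic silyloxydiene ester F8, the racemic allylic alcohol F9 and the racemic trienal F10. The catalyst-controlled cycloaddition of step 10 then turns the two enantiomers of F10 into two diastereomers, 16 and its C4-epimer F11 (4β-CH3, 4α-CH2OTBS), which differ in the axial or equatorial placement of the silyloxymethyl group and should be separable by chromatography.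

Step 12. Transmetalation of the hindered alkylborane may be slow, chloroprene may polymerise or be lost by evaporation, and β-hydride elimination may compete. Fallback (sp3 electrophile with a dienyl Grignard reagent in place of sp3 borane with dienyl chloride), setting out from 17 and returning at 20: hydroboration of 17 as before and oxidation of 19 (NaBO3·4H2O, THF/H2O) should give 19-[(tert-butyldimethylsilyl)oxy]-7-[(triisopropylsilyl)oxy]-13,14,15,16-tetranorlabd-6-en-12-ol F12. TsCl/pyridine gives the C12 tosylate F13. Chloroprene 18 and Mg (THF, catalytic ZnCl2) give buta-1,3-dien-2-ylmagnesium chloride F14, which is coupled with F13 under Li2CuCl4 catalysis (THF, −20 → 0 °C) to give 20.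

**Further compounds**

F1 | step 10 | (2E,7S,8E)-7-{[(tert-butyldimethylsilyl)oxy]methyl}-3,7-dimethyl-10-oxododeca-2,8-dienoic acid | OC(=O)/C=C(\C)CCC[C@](C)(CO[Si](C)(C)C(C)(C)C)/C=C/C(=O)CC
F2 | step 10 | (4S)-4-benzyl-3-[(2E,7S,8E)-7-{[(tert-butyldimethylsilyl)oxy]methyl}-3,7-dimethyl-10-oxododeca-2,8-dienoyl]-1,3-oxazolidin-2-one | O=C(/C=C(\C)CCC[C@](C)(CO[Si](C)(C)C(C)(C)C)/C=C/C(=O)CC)N1[C@@H](Cc2ccccc2)COC1=O
F3 | step 10 | (4S)-4-benzyl-3-[(2E,7S,8E,10Z)-7-{[(tert-butyldimethylsilyl)oxy]methyl}-3,7-dimethyl-10-[(triisopropylsilyl)oxy]dodeca-2,8,10-trienoyl]-1,3-oxazolidin-2-one | O=C(/C=C(\C)CCC[C@](C)(CO[Si](C)(C)C(C)(C)C)/C=C/C(O[Si](C(C)C)(C(C)C)C(C)C)=C/C)N1[C@@H](Cc2ccccc2)COC1=O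
F4 | step 10 | (4S)-4-benzyl-3-{19-[(tert-butyldimethylsilyl)oxy]-7-[(triisopropylsilyl)oxy]-12,13,14,15,16-pentanorlabd-6-en-11-oyl}-1,3-oxazolidin-2-one | O=C([C@H]1[C@@H](C)C(O[Si](C(C)C)(C(C)C)C(C)C)=C[C@H]2[C@@](C)(CO[Si](C)(C)C(C)(C)C)CCC[C@@]21C)N1[C@@H](Cc2ccccc2)COC1=O
F5 | step 10 | 19-[(tert-butyldimethylsilyl)oxy]-7-[(triisopropylsilyl)oxy]-12,13,14,15,16-pentanorlabd-6-en-11-ol | OC[C@H]1[C@@H](C)C(O[Si](C(C)C)(C(C)C)C(C)C)=C[C@H]2[C@@](C)(CO[Si](C)(C)C(C)(C)C)CCC[C@@]21C
F6 | step 5 | racemic methyl (2E)-7-{[(tert-butyldimethylsilyl)oxy]methyl}-3,7-dimethylnona-2,8-dienoate | COC(=O)/C=C(\C)CCCC(C)(CO[Si](C)(C)C(C)(C)C)C=C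
F7 | step 5 | racemic methyl (2E,8E)-7-{[(tert-butyldimethylsilyl)oxy]methyl}-3,7-dimethyl-10-oxododeca-2,8-dienoate | COC(=O)/C=C(\C)CCCC(C)(CO[Si](C)(C)C(C)(C)C)/C=C/C(=O)CC
F8 | step 5 | racemic methyl (2E,8E,10Z)-7-{[(tert-butyldimethylsilyl)oxy]methyl}-3,7-dimethyl-10-[(triisopropylsilyl)oxy]dodeca-2,8,10-trienoate | COC(=O)/C=C(\C)CCCC(C)(CO[Si](C)(C)C(C)(C)C)/C=C/C(O[Si](C(C)C)(C(C)C)C(C)C)=C/C
F9 | step 5 | racemic (2E,8E,10Z)-7-{[(tert-butyldimethylsilyl)oxy]methyl}-3,7-dimethyl-10-[(triisopropylsilyl)oxy]dodeca-2,8,10-trien-1-ol | OC/C=C(\C)CCCC(C)(CO[Si](C)(C)C(C)(C)C)/C=C/C(O[Si](C(C)C)(C(C)C)C(C)C)=C/C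
F10 | step 5 | racemic (2E,8E,10Z)-7-{[(tert-butyldimethylsilyl)oxy]methyl}-3,7-dimethyl-10-[(triisopropylsilyl)oxy]dodeca-2,8,10-trienal | O=C/C=C(\C)CCCC(C)(CO[Si](C)(C)C(C)(C)C)/C=C/C(O[Si](C(C)C)(C(C)C)C(C)C)=C/C
F11 | step 5 | C4-epimer of 16: 18-[(tert-butyldimethylsilyl)oxy]-7-[(triisopropylsilyl)oxy]-12,13,14,15,16-pentanorlabd-6-en-11-al (4β-CH3, 4α-CH2OTBS) | O=C[C@H]1[C@@H](C)C(O[Si](C(C)C)(C(C)C)C(C)C)=C[C@H]2[C@](C)(CO[Si](C)(C)C(C)(C)C)CCC[C@@]21C
F12 | step 12 | 19-[(tert-butyldimethylsilyl)oxy]-7-[(triisopropylsilyl)oxy]-13,14,15,16-tetranorlabd-6-en-12-ol | OCC[C@H]1[C@@H](C)C(O[Si](C(C)C)(C(C)C)C(C)C)=C[C@H]2[C@@](C)(CO[Si](C)(C)C(C)(C)C)CCC[C@@]21C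
F13 | step 12 | 19-[(tert-butyldimethylsilyl)oxy]-7-[(triisopropylsilyl)oxy]-13,14,15,16-tetranorlabd-6-en-12-yl 4-methylbenzenesulfonate | Cc1ccc(cc1)S(=O)(=O)OCC[C@H]1[C@@H](C)C(O[Si](C(C)C)(C(C)C)C(C)C)=C[C@H]2[C@@](C)(CO[Si](C)(C)C(C)(C)C)CCC[C@@]21C
F14 | step 12 | buta-1,3-dien-2-ylmagnesium chloride | C=CC(=C)[Mg]Cl
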